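## Structural features

- The target is a linear trimeric acylphloroglucinol. Three benzene rings are joined by two CH2 bridges (ring A–CH2–ring B–CH2–ring C), and every ring carbon is substituted.
- Ring B is a phloroglucinol with hydroxyls at C2, C4 and C6. It carries the (R)-2-methylbutanoyl group at C1, the bridge to ring A at C3 and the bridge to ring C at C5.
- Rings A and C are the same 2,6-dihydroxy-4-methoxy-5-methylphenyl unit and differ only in the acyl group (acetyl on A, 2-methylpropanoyl on C). In both, the methoxy group sits between the methyl and the acyl group.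
- The only stereocentre is the α-carbon of the C1 acyl chain. It has no stereogenic neighbour, but it is α to an aryl ketone and can be lost by enolisation (base, warm Lewis acid) or through a ketene from an activated acid derivative.
- Fragile elements are the electron-rich polyphenol (oxidation), the diarylmethane bridges (cleavage and scrambling in strong acid or alkali) and the methyl ethers ortho to ketones (Lewis-acid dealkylation).
- The real difficulty is constitutional. Ring B must carry two different, nearly indistinguishable arms, so a one-pot condensation of monomers would give statistical mixtures; the outer rings also need the less accessible methylation pattern.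
- The key step uses the strict alternation on ring B: oxygen-bearing C2, C4, C6 and carbon-bearing C1, C3, C5. A 3-siloxy vinylketene supplies C6, C1, C2 and C3 (with the ring A arm on C3). A siloxyalkyne supplies C4 and C5 (with the ring C arm on C5). The bonds C3–C4 and C5–C6 are formed.

## Logic of the disconnections

**32 ⇒ 31.** The aryl–acyl bond at C1 of ring B is cut and the acyl group is returned to the C6 oxygen (Fries retron). C1 is the carbon the annulation leaves as C–H and is the only unsubstituted ring carbon in the molecule, so the acyl group can migrate nowhere else. The ester holds exactly one acyl equivalent, and the stereocentre comes unchanged from 28. The forward step needs a Lewis acid that ionises the ester cold enough not to enolise the product or open the bridges. For that reason all benzyl and silyl groups are removed first, so no benzyl cation can be released beside the nucleophilic ring B.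

**31 ⇒ 30 ⇒ 29 ⇒ 27 + 28.** Two O–Si bonds, four O–CH2Ph bonds and the ester C–O bond are cut. 27 has a single free hydroxyl, so the ester position is unambiguous. The forward steps must leave the aryl ester in place (neutral hydrogenolysis, weakly acidic fluoride) and must not racemise 28 during esterification.

**27 ⇒ 26 ⇒ 15 + 25 (key).** Ring B bonds C3–C4 and C5–C6 are cut; the C6–C1 bond is broken and re-formed during the cascade. Each partner carries one arm, so the A/C differentiation problem disappears and a hexasubstituted ring arises from two fragments of similar size. Atom mapping confirms the constitution of 27: the arm of 25 ends beside the free hydroxyl and the arm of 15 ends between the two silyloxy carbons. The demand is regiocontrol in the ketene–alkyne union under neutral thermal conditions. Both partners carry their arm ketones as silyl enol ethers, which are hydrolysed in 26 → 27, because every practical route to a siloxyalkyne passes through an organolithium and an ynolate that a free aryl ketone would not survive.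

**15 ⇒ 14.** The two ring bonds between the C(=O)–CH2 unit and the alkyne carbons are cut ([2+2] retron). The cyclobutenone then comes from the same kind of alkyne as 25, so both arms pass through one common sequence. The forward step needs an alkyne electron-rich enough to add unactivated ketene, and 15 must be kept dry.

**14 ⇒ 11 (through 12, 13); 25 ⇒ 22 (through 23, 24).** The O–Si bond and the C(sp)–O bond are cut, back to terminal alkynes. Oxygenation of a lithium acetylide followed by O-silylation is the general route to siloxyalkynes. It demands the absence of electrophilic or enolisable carbonyl groups, which the enol ethers 11 and 22 ensure.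

**11 ⇒ 10 ⇒ 9 ⇒ 8 ⇒ 7; 22 ⇒ 21 ⇒ 20 ⇒ 19 ⇒ 18.** The enol O–Si bond, the CH2–C(sp) bond, the C–Br bond and one C–H bond of the CH2OH group are cut in turn. The bridge carbon is thereby traced back to a formyl group. The forward steps need an ethynyl transfer that tolerates a ketone (zinc) and a hydride reduction selective for the aldehyde.

**7 ⇒ 6 ⇒ 4 + 5; 18 ⇒ 17 ⇒ 4 + 16.** The two O–benzyl bonds and the aryl–acyl bond are cut. 4 is the point of divergence and receives either acyl group at its single free ring carbon. The acylation must not cleave the neighbouring methyl ether.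

**4 ⇒ 3 ⇒ 1.** The O–CH3 bond and the aryl–CHO bond are cut. Formylating first makes one hydroxyl unique (para to the aldehyde, not hydrogen-bonded to it), so the methyl group lands between the ring methyl and the future acyl position. The formyl carbon later becomes the bridge carbon. The forward steps must stop at mono-formylation and mono-methylation.

## Other disconnections considered

**Alternative 1:** The C1–C(acyl) bond and the C2–O bond of ring B are cut, taking ring B back to a dialkoxy aryne and acid 28.
- Forward key step: CsF releases the aryne from an ortho-silylaryl triflate. The carboxylate adds through oxygen and the resulting aryl anion attacks the ester carbonyl, giving the ortho-hydroxyaryl ketone A1.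
- In favour: the chiral ketone is installed from the unmodified acid in one operation, without a Lewis acid, and the ortho hydroxyl/acyl relationship arises automatically. On the installation of the acyl group alone this is the better plan, since it avoids the ester/Fries pair.
- Against: A1 is only a ring B monomer. Both bridges must then be made by electrophilic benzylation of a ketone-deactivated ring at two poorly differentiated positions with two different arms. Basic fluoride at elevated temperature also exposes the α-stereocentre, and the aryne precursor needs its own sequence.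
- Comparison: structurally it solves the easier part (C1/C2), while the chosen plan solves the placing of two different arms. Mechanistically both are regiocontrolled by oxygen substituents, one by a polar σ-insertion and the other by a pericyclic cascade. In step count it is shorter to the acyl ketone, but likely no shorter overall once the arms are attached.

**Alternative 2:** Two C–C bonds of an outer ring are cut: C(methyl)–C(methoxy) and C(acetyl)–C(hydroxyl).
- Forward key step: a 1,3-bis(silyloxy)diene derived from a β-keto ester adds to a β-methoxy alkynone and aromatises with loss of methanol, giving the ring A monomer A2.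
- In favour: the awkward pattern (methoxy between methyl and acyl) is fixed by construction, with no selective methylation and no Friedel–Crafts acylation beside a methyl ether. On side-ring regiocontrol it is the equal or the better of the chosen plan, and it reaches the acyl/methoxy pattern in fewer steps than steps 1–3.
- Against: it builds monomers only. The bridge carbon must still be introduced by formylation, and the unsymmetrical union of the three rings is not addressed. A β-alkoxy alkynone is a deactivated dienophile, and ring C needs its own alkynone.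
- Comparison: it complements rather than competes, since A2 after formylation would lead to 6. Mechanistically it is a polar stepwise cycloaddition–elimination against a thermal electrocyclic cascade. It is better for the outer rings in step count and neutral for the molecule as a whole.

**Alternative 3:** The C1–C6 bond of ring B is cut, opening it to a triketo ester chain that carries the chiral acyl terminus and the ring C arm.
- Forward key step: with Mg(OCH3)2 in methanol the carbanion between the two ketones nearest the chiral end acylates the ester carbonyl (intramolecular Claisen condensation), closing ring B to the dimer A3.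
- In favour: ring B is formed with its acyl group in place, so no late acyl shift is needed; on this point it is the better. A3 has only one free ring carbon, so the ring A arm can be attached without statistical mixtures, which makes it the equal of the chosen plan on arm differentiation.
- Against: the stereocentre lies α to a polyketone under alkoxide, where enolisation towards it is easy. Aldol closure and pyrone formation compete with the Claisen mode. The branched polyketide chain requires a long linear preparation, and the last bridge is still made by electrophilic benzylation.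
- Comparison: structurally it gives one arm and the acyl group against both arms without the acyl group. Mechanistically it is enolate chemistry under basic equilibrating conditions against a neutral pericyclic cascade. It is expected to be longer and to put the stereocentre at greater risk.

Key step: step 18

Assumption: commercial (R)-2-methylbutanoic acid of high enantiomeric purity is the only source of chirality, and ketene is supplied as a gas from a laboratory generator.

Abbreviations used in names:
- ArA = 3-acetyl-2,6-bis(benzyloxy)-4-methoxy-5-methylphenyl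
- ArA* = ArA with the acetyl group as its tert-butyldimethylsilyl (TBS) enol ether, 1-(TBS-oxy)ethenyl
- ArC = 2,6-bis(benzyloxy)-4-methoxy-3-methyl-5-(2-methylpropanoyl)phenyl
- ArC* = ArC with the ketone as its TBS enol ether, 1-(TBS-oxy)-2-methylprop-1-en-1-yl
- HO-ArA, HO-ArC = ArA, ArC with both benzyloxy groups replaced by hydroxyl
- TIPS = triisopropylsilyl; Bn = benzyl; DPEphos = (Ph2PC6H4)2O; DIC = N,N′-diisopropylcarbodiimide; DMAP = 4-(dimethylamino)pyridine

## Route

Step 1
Reactants: 1 2-methylbenzene-1,3,5-triol
Product: 3 2,4,6-trihydroxy-3-methylbenzaldehyde, via aryl iminium chloride 2 (not isolated)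
Conditions: POCl3, DMF, EtOAc, 0 °C → rt; then H2O, 50 °C
Reagents that add atoms: N,N-dimethylformamide (formyl carbon), CN(C)C=O; water (formyl oxygen), O
Why: Vilsmeier–Haack formylation; the two unsubstituted ring carbons of 1 are equivalent and strongly activated, and the iminium salt 2 deactivates the ring against a second attack until it is hydrolysed.

Step 2
Reactants: 3 2,4,6-trihydroxy-3-methylbenzaldehyde
Product: 4 2,6-dihydroxy-4-methoxy-3-methylbenzaldehyde
Conditions: (CH3O)2SO2 (1.0 equiv), K2CO3 (1.0 equiv), acetone, rt
Reagents that add atoms: dimethyl sulfate, COS(=O)(=O)OC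
Why: Williamson O-methylation under stoichiometric control; the 4-hydroxyl is para to the aldehyde, the most acidic and not held in a hydrogen bond to it, so the methoxy group should land between the ring methyl and the remaining free ring carbon.

Step 3
Reactants: 4 2,6-dihydroxy-4-methoxy-3-methylbenzaldehyde; 5 acetyl chloride
Product: 6 3-acetyl-2,6-dihydroxy-4-methoxy-5-methylbenzaldehyde
Conditions: AlCl3, CH2Cl2/PhNO2, 0 °C → rt
Reagents that add atoms: none
Why: Friedel–Crafts acylation at the single unsubstituted ring carbon, which is ortho to OMe and OH, para to the other OH and meta to the aldehyde; a second acylation of an acylphloroglucinol is a facile known process, and low temperature plus chelation of the new ketone to the adjacent phenoxide should spare the methyl ether.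

Step 4
Reactants: 6 3-acetyl-2,6-dihydroxy-4-methoxy-5-methylbenzaldehyde
Product: 7 3-acetyl-2,6-bis(benzyloxy)-4-methoxy-5-methylbenzaldehyde
Conditions: BnBr, K2CO3, Bu4NI (cat.), DMF, 50 °C
Reagents that add atoms: benzyl bromide, BrCc1ccccc1
Why: Williamson etherification of both chelated hydroxyls; the ring has no free carbon, so C-benzylation cannot compete, and the benzyl ethers withstand the hydride, organometallic and thermal steps that follow.

Step 5
Reactants: 7 3-acetyl-2,6-bis(benzyloxy)-4-methoxy-5-methylbenzaldehyde
Product: 8 1-[2,4-bis(benzyloxy)-3-(hydroxymethyl)-6-methoxy-5-methylphenyl]ethan-1-one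
Conditions: NaBH4, THF/MeOH, −10 °C
Reagents that add atoms: none
Why: Hydride reduction chemoselective for the aldehyde; the aryl methyl ketone is flanked by OMe and OBn, twisted out of conjugation and shielded, and should react much more slowly.

Step 6
Reactants: 8 1-[2,4-bis(benzyloxy)-3-(hydroxymethyl)-6-methoxy-5-methylphenyl]ethan-1-one
Product: 9 1-[2,4-bis(benzyloxy)-3-(bromomethyl)-6-methoxy-5-methylphenyl]ethan-1-one
Conditions: CBr4, PPh3, CH2Cl2, 0 °C
Reagents that add atoms: carbon tetrabromide, BrC(Br)(Br)Br
Why: Appel bromination under neutral conditions; the doubly ortho-alkoxy benzylic bromide is highly reactive and is used without delay.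

Step 7
Reactants: 9 1-[2,4-bis(benzyloxy)-3-(bromomethyl)-6-methoxy-5-methylphenyl]ethan-1-one
Product: 10 1-[2,4-bis(benzyloxy)-6-methoxy-5-methyl-3-(prop-2-yn-1-yl)phenyl]ethan-1-one
Conditions: HC≡CMgBr, ZnBr2, THF, 0 °C; then 9, PdCl2(DPEphos) (5 mol %), THF, rt
Reagents that add atoms: ethynylmagnesium bromide (used as ethynylzinc bromide), C#C[Mg]Br
Why: Negishi benzyl–alkynyl cross-coupling; the ethynylzinc halide is too weakly basic and nucleophilic to attack the ketone, and an excess suppresses benzylation at both ends of the ethynyl unit.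

Step 8
Reactants: 10 1-[2,4-bis(benzyloxy)-6-methoxy-5-methyl-3-(prop-2-yn-1-yl)phenyl]ethan-1-one
Product: 11 tert-butyl({1-[2,4-bis(benzyloxy)-6-methoxy-5-methyl-3-(prop-2-yn-1-yl)phenyl]ethenyl}oxy)dimethylsilane
Conditions: TBSOTf, Et3N, CH2Cl2, 0 °C → rt
Reagents that add atoms: tert-butyldimethylsilyl trifluoromethanesulfonate, CC(C)(C)[Si](C)(C)OS(=O)(=O)C(F)(F)F
Why: Soft enolisation (carbonyl O-silylation, then deprotonation by Et3N) gives the silyl enol ether, which masks the acetyl group against the organolithium and peroxide reagents of step 9 and is removed by dilute acid in step 18; the terminal alkyne is not silylated without a metal catalyst.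

Step 9
Reactants: 11 tert-butyl({1-[2,4-bis(benzyloxy)-6-methoxy-5-methyl-3-(prop-2-yn-1-yl)phenyl]ethenyl}oxy)dimethylsilane
Product: 14 ring A-armed siloxyalkyne, [3-(ArA*)prop-1-yn-1-yl]oxy-triisopropylsilane, via lithium acetylide 12 (not isolated), via lithium ynolate 13 (not isolated)
Conditions: n-BuLi, THF, −78 °C; LiOOt-Bu (from t-BuOOH and LiN(SiMe3)2), THF, −78 → 0 °C; TIPSOTf, −78 °C → rt; non-aqueous work-up
Reagents that add atoms: tert-butyl hydroperoxide (as its lithium salt), CC(C)(C)OO; triisopropylsilyl trifluoromethanesulfonate, CC(C)[Si](OS(=O)(=O)C(F)(F)F)(C(C)C)C(C)C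
Why: Electrophilic oxygenation of the lithium acetylide by lithium tert-butyl peroxide gives the ynolate, and the bulky, hard silyl triflate traps it at oxygen; this is the established conversion of terminal alkynes into siloxyalkynes, and the enol ether and benzyl ethers are inert to it.

Step 10
Reactants: 14 ring A-armed siloxyalkyne
Product: 15 ring A-armed cyclobutenone, 2-(ArA*-methyl)-3-[(triisopropylsilyl)oxy]cyclobut-2-en-1-one
Conditions: CH2=C=O (gas, excess), CH2Cl2, 0 °C → rt; used crude
Reagents that add atoms: ketene, C=C=O
Why: [2+2] cycloaddition of ketene with an electron-rich siloxyalkyne; the alkyne carbon remote from oxygen bonds to the ketene carbonyl carbon, which places the arm on C2 and the siloxy group on C3, and the silyl enol ether is not nucleophilic enough to add unactivated ketene.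

Step 11
Reactants: 4 2,6-dihydroxy-4-methoxy-3-methylbenzaldehyde; 16 2-methylpropanoyl chloride (isobutyryl chloride)
Product: 17 2,6-dihydroxy-4-methoxy-3-methyl-5-(2-methylpropanoyl)benzaldehyde
Conditions: AlCl3, CH2Cl2/PhNO2, 0 °C → rt
Reagents that add atoms: none
Why: Friedel–Crafts acylation at the only free ring carbon, as in step 3; the regiochemistry is fixed by substitution and the methyl ether is protected by low temperature and phenoxide chelation of the new ketone.

Step 12
Reactants: 17 2,6-dihydroxy-4-methoxy-3-methyl-5-(2-methylpropanoyl)benzaldehyde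
Product: 18 2,6-bis(benzyloxy)-4-methoxy-3-methyl-5-(2-methylpropanoyl)benzaldehyde
Conditions: BnBr, K2CO3, Bu4NI (cat.), DMF, 50 °C
Reagents that add atoms: benzyl bromide, BrCc1ccccc1
Why: Williamson etherification of both hydroxyls, as in step 4; no ring carbon is free for C-alkylation.

Step 13
Reactants: 18 2,6-bis(benzyloxy)-4-methoxy-3-methyl-5-(2-methylpropanoyl)benzaldehyde
Product: 19 1-[2,4-bis(benzyloxy)-3-(hydroxymethyl)-6-methoxy-5-methylphenyl]-2-methylpropan-1-one
Conditions: NaBH4, THF/MeOH, −10 °C
Reagents that add atoms: none
Why: Hydride reduction selective for the aldehyde; the doubly ortho-substituted aryl isopropyl ketone is even more hindered than the acetyl group in step 5.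

Step 14
Reactants: 19 1-[2,4-bis(benzyloxy)-3-(hydroxymethyl)-6-methoxy-5-methylphenyl]-2-methylpropan-1-one
Product: 20 1-[2,4-bis(benzyloxy)-3-(bromomethyl)-6-methoxy-5-methylphenyl]-2-methylpropan-1-one
Conditions: CBr4, PPh3, CH2Cl2, 0 °C
Reagents that add atoms: carbon tetrabromide, BrC(Br)(Br)Br
Why: Appel bromination under neutral conditions, as in step 6; the bromide is used at once.

Step 15
Reactants: 20 1-[2,4-bis(benzyloxy)-3-(bromomethyl)-6-methoxy-5-methylphenyl]-2-methylpropan-1-one
Product: 21 1-[2,4-bis(benzyloxy)-6-methoxy-5-methyl-3-(prop-2-yn-1-yl)phenyl]-2-methylpropan-1-one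
Conditions: HC≡CMgBr, ZnBr2, THF, 0 °C; then 20, PdCl2(DPEphos) (5 mol %), THF, rt
Reagents that add atoms: ethynylmagnesium bromide (used as ethynylzinc bromide), C#C[Mg]Br
Why: Negishi benzyl–alkynyl cross-coupling, as in step 7; the zinc acetylide leaves the hindered ketone untouched.

Step 16
Reactants: 21 1-[2,4-bis(benzyloxy)-6-methoxy-5-methyl-3-(prop-2-yn-1-yl)phenyl]-2-methylpropan-1-one
Product: 22 tert-butyl({1-[2,4-bis(benzyloxy)-6-methoxy-5-methyl-3-(prop-2-yn-1-yl)phenyl]-2-methylprop-1-en-1-yl}oxy)dimethylsilane
Conditions: TBSOTf, Et3N, CH2Cl2, 0 → 40 °C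
Reagents that add atoms: tert-butyldimethylsilyl trifluoromethanesulfonate, CC(C)(C)[Si](C)(C)OS(=O)(=O)C(F)(F)F
Why: Soft enolisation to the tetrasubstituted silyl enol ether; the powerful silyl triflate activates the hindered carbonyl so that Et3N can remove the methine proton, and the mask serves the same purpose as in step 8.

Step 17
Reactants: 22 tert-butyl({1-[2,4-bis(benzyloxy)-6-methoxy-5-methyl-3-(prop-2-yn-1-yl)phenyl]-2-methylprop-1-en-1-yl}oxy)dimethylsilane
Product: 25 ring C-armed siloxyalkyne, [3-(ArC*)prop-1-yn-1-yl]oxy-triisopropylsilane, via lithium acetylide 23 (not isolated), via lithium ynolate 24 (not isolated)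
Conditions: n-BuLi, THF, −78 °C; LiOOt-Bu (from t-BuOOH and LiN(SiMe3)2), THF, −78 → 0 °C; TIPSOTf, −78 °C → rt; non-aqueous work-up
Reagents that add atoms: tert-butyl hydroperoxide (as its lithium salt), CC(C)(C)OO; triisopropylsilyl trifluoromethanesulfonate, CC(C)[Si](OS(=O)(=O)C(F)(F)F)(C(C)C)C(C)C
Why: Acetylide oxygenation to the ynolate and O-silylation, as in step 9; with the ketone masked, the terminal alkyne is the only site the organolithium can attack.

Step 18
Reactants: 15 ring A-armed cyclobutenone; 25 ring C-armed siloxyalkyne
Product: 27 ring B phenol, 2-(ArC-methyl)-4-(ArA-methyl)-3,5-bis[(triisopropylsilyl)oxy]phenol, via bis(silyl enol ether) phenol 26 (not isolated)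
Conditions: toluene (degassed), 80 °C then 110 °C; then 1 M HCl, THF, 0 °C → rt
Reagents that add atoms: none
Why: Heating opens 15 by four-electron electrocyclic cleavage of the C(=O)–CH2 ring bond to a 3-siloxy vinylketene bearing the ring A arm. Its carbonyl carbon is attacked by the alkyne carbon of 25 remote from oxygen, and this [2+2] cycloaddition forms ring B bonds C5–C6 and C3–C4. The 4-vinylcyclobutenone so formed opens again to a dienylketene, whose six-electron disrotatory electrocyclisation closes the six-membered carbocycle (C6–C1), and enolisation gives phenol 26. The closest known reaction is the Danheiser benzannulation of cyclobutenones with siloxyalkynes. No stereocentre is created. The selectivity required is regiochemical and is secured by the polarisation of the siloxyalkyne, which puts the ring C arm next to the new hydroxyl and the ring A arm between the two silyloxy carbons; the two arms come from separate partners, so no statistical mixture can arise. Benzyl ethers, silyl ethers and the masked ketones are inert under the neutral thermal conditions, and the dilute acid afterwards hydrolyses only the two silyl enol ethers to the aryl ketones of 27.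

Step 19
Reactants: 27 ring B phenol; 28 (2R)-2-methylbutanoic acid
Product: 29 2-(ArC-methyl)-4-(ArA-methyl)-3,5-bis[(triisopropylsilyl)oxy]phenyl (2R)-2-methylbutanoate
Conditions: DIC, DMAP (10 mol %), CH2Cl2, 0 °C → rt
Reagents that add atoms: none
Why: Steglich esterification of the only free hydroxyl puts exactly one acyl equivalent on the C6 oxygen, next to C1; the cold, nearly neutral carbodiimide conditions should not enolise the α-stereocentre of 28.

Step 20
Reactants: 29 2-(ArC-methyl)-4-(ArA-methyl)-3,5-bis[(triisopropylsilyl)oxy]phenyl (2R)-2-methylbutanoate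
Product: 30 2-(HO-ArC-methyl)-4-(HO-ArA-methyl)-3,5-bis[(triisopropylsilyl)oxy]phenyl (2R)-2-methylbutanoate
Conditions: H2 (1 atm), Pd/C (10 wt %), EtOAc, rt
Reagents that add atoms: none
Why: Hydrogenolysis of the four benzyl ethers under neutral conditions; it precedes the acyl shift so that no benzyl cation can later be released by a Lewis acid beside the nucleophilic ring B, and the aryl ester, the silyl ethers and the hindered ketones are not expected to react.

Step 21
Reactants: 30 2-(HO-ArC-methyl)-4-(HO-ArA-methyl)-3,5-bis[(triisopropylsilyl)oxy]phenyl (2R)-2-methylbutanoate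
Product: 31 3,5-dihydroxy-2-(HO-ArC-methyl)-4-(HO-ArA-methyl)phenyl (2R)-2-methylbutanoate
Conditions: HF·pyridine, THF, 0 °C → rt
Reagents that add atoms: none
Why: Fluoride cleavage of the two aryl silyl ethers in a weakly acidic medium that should neither transesterify the aryl ester nor epimerise it; ring B is thereby brought to its most electron-rich form for the acyl shift.

Step 22
Reactants: 31 3,5-dihydroxy-2-(HO-ArC-methyl)-4-(HO-ArA-methyl)phenyl (2R)-2-methylbutanoate
Product: 32 (2R)-1-{3-[(3-acetyl-2,6-dihydroxy-4-methoxy-5-methylphenyl)methyl]-5-{[2,6-dihydroxy-4-methoxy-3-methyl-5-(2-methylpropanoyl)phenyl]methyl}-2,4,6-trihydroxyphenyl}-2-methylbutan-1-one (target)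
Conditions: TiCl4, CH2Cl2/MeNO2, −20 °C → rt; then 1 M HCl
Reagents that add atoms: none
Why: Fries rearrangement; the Lewis acid ionises the aryl ester and the acyl group is returned to C1, the only unsubstituted ring carbon in the molecule, ortho to two oxygens and para to the third. Any acyl group that reaches an arm oxygen can only return, so the chelated C1 ketone is the sink, and low temperature in the absence of base should preserve the (R) centre.

## Compound list

1 | 2-methylbenzene-1,3,5-triol | Cc1c(O)cc(O)cc1O | starting material
2 | [(2,4,6-trihydroxy-3-methylphenyl)methylidene]dimethylammonium chloride | C[N+](C)=Cc1c(O)cc(O)c(C)c1O.[Cl-] | intermediate (not isolated)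
3 | 2,4,6-trihydroxy-3-methylbenzaldehyde | Cc1c(O)cc(O)c(C=O)c1O | intermediate
4 | 2,6-dihydroxy-4-methoxy-3-methylbenzaldehyde | COc1cc(O)c(C=O)c(O)c1C | intermediate
5 | acetyl chloride | CC(Cl)=O | starting material
6 | 3-acetyl-2,6-dihydroxy-4-methoxy-5-methylbenzaldehyde | CC(=O)c1c(O)c(C=O)c(O)c(C)c1OC | intermediate
7 | 3-acetyl-2,6-bis(benzyloxy)-4-methoxy-5-methylbenzaldehyde | CC(=O)c1c(OCc2ccccc2)c(C=O)c(OCc2ccccc2)c(C)c1OC | intermediate
8 | 1-[2,4-bis(benzyloxy)-3-(hydroxymethyl)-6-methoxy-5-methylphenyl]ethan-1-one | CC(=O)c1c(OCc2ccccc2)c(CO)c(OCc2ccccc2)c(C)c1OC | intermediate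
9 | 1-[2,4-bis(benzyloxy)-3-(bromomethyl)-6-methoxy-5-methylphenyl]ethan-1-one | CC(=O)c1c(OCc2ccccc2)c(CBr)c(OCc2ccccc2)c(C)c1OC | intermediate
10 | 1-[2,4-bis(benzyloxy)-6-methoxy-5-methyl-3-(prop-2-yn-1-yl)phenyl]ethan-1-one | CC(=O)c1c(OCc2ccccc2)c(CC#C)c(OCc2ccccc2)c(C)c1OC | intermediate
11 | tert-butyl({1-[2,4-bis(benzyloxy)-6-methoxy-5-methyl-3-(prop-2-yn-1-yl)phenyl]ethenyl}oxy)dimethylsilane | C=C(O[Si](C)(C)C(C)(C)C)c1c(OCc2ccccc2)c(CC#C)c(OCc2ccccc2)c(C)c1OC | intermediate
12 | lithium acetylide of 11 | [Li+].[C-]#CCc1c(OCc2ccccc2)c(C)c(OC)c(C(=C)O[Si](C)(C)C(C)(C)C)c1OCc1ccccc1 | intermediate (not isolated)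
13 | lithium 3-(ArA*)prop-1-yn-1-olate | [Li+].[O-]C#CCc1c(OCc2ccccc2)c(C)c(OC)c(C(=C)O[Si](C)(C)C(C)(C)C)c1OCc1ccccc1 | intermediate (not isolated)
14 | ring A-armed siloxyalkyne, [3-(ArA*)prop-1-yn-1-yl]oxy-triisopropylsilane | C=C(O[Si](C)(C)C(C)(C)C)c1c(OCc2ccccc2)c(CC#CO[Si](C(C)C)(C(C)C)C(C)C)c(OCc2ccccc2)c(C)c1OC | intermediate
15 | ring A-armed cyclobutenone, 2-(ArA*-methyl)-3-[(triisopropylsilyl)oxy]cyclobut-2-en-1-one | C=C(O[Si](C)(C)C(C)(C)C)c1c(OCc2ccccc2)c(CC2=C(O[Si](C(C)C)(C(C)C)C(C)C)CC2=O)c(OCc2ccccc2)c(C)c1OC | intermediate
16 | 2-methylpropanoyl chloride (isobutyryl chloride) | CC(C)C(Cl)=O | starting material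
17 | 2,6-dihydroxy-4-methoxy-3-methyl-5-(2-methylpropanoyl)benzaldehyde | CC(C)C(=O)c1c(O)c(C=O)c(O)c(C)c1OC | intermediate
18 | 2,6-bis(benzyloxy)-4-methoxy-3-methyl-5-(2-methylpropanoyl)benzaldehyde | CC(C)C(=O)c1c(OCc2ccccc2)c(C=O)c(OCc2ccccc2)c(C)c1OC | intermediate
19 | 1-[2,4-bis(benzyloxy)-3-(hydroxymethyl)-6-methoxy-5-methylphenyl]-2-methylpropan-1-one | CC(C)C(=O)c1c(OCc2ccccc2)c(CO)c(OCc2ccccc2)c(C)c1OC | intermediate
20 | 1-[2,4-bis(benzyloxy)-3-(bromomethyl)-6-methoxy-5-methylphenyl]-2-methylpropan-1-one | CC(C)C(=O)c1c(OCc2ccccc2)c(CBr)c(OCc2ccccc2)c(C)c1OC | intermediate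
21 | 1-[2,4-bis(benzyloxy)-6-methoxy-5-methyl-3-(prop-2-yn-1-yl)phenyl]-2-methylpropan-1-one | CC(C)C(=O)c1c(OCc2ccccc2)c(CC#C)c(OCc2ccccc2)c(C)c1OC | intermediate
22 | tert-butyl({1-[2,4-bis(benzyloxy)-6-methoxy-5-methyl-3-(prop-2-yn-1-yl)phenyl]-2-methylprop-1-en-1-yl}oxy)dimethylsilane | CC(C)=C(O[Si](C)(C)C(C)(C)C)c1c(OCc2ccccc2)c(CC#C)c(OCc2ccccc2)c(C)c1OC | intermediate
23 | lithium acetylide of 22 | [Li+].[C-]#CCc1c(OCc2ccccc2)c(C)c(OC)c(C(=C(C)C)O[Si](C)(C)C(C)(C)C)c1OCc1ccccc1 | intermediate (not isolated)
24 | lithium 3-(ArC*)prop-1-yn-1-olate | [Li+].[O-]C#CCc1c(OCc2ccccc2)c(C)c(OC)c(C(=C(C)C)O[Si](C)(C)C(C)(C)C)c1OCc1ccccc1 | intermediate (not isolated)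
25 | ring C-armed siloxyalkyne, [3-(ArC*)prop-1-yn-1-yl]oxy-triisopropylsilane | CC(C)=C(O[Si](C)(C)C(C)(C)C)c1c(OCc2ccccc2)c(CC#CO[Si](C(C)C)(C(C)C)C(C)C)c(OCc2ccccc2)c(C)c1OC | intermediate
26 | 2-(ArC*-methyl)-4-(ArA*-methyl)-3,5-bis[(triisopropylsilyl)oxy]phenol | Oc1cc(O[Si](C(C)C)(C(C)C)C(C)C)c(Cc2c(OCc3ccccc3)c(C)c(OC)c(C(=C)O[Si](C)(C)C(C)(C)C)c2OCc2ccccc2)c(O[Si](C(C)C)(C(C)C)C(C)C)c1Cc1c(OCc2ccccc2)c(C)c(OC)c(C(=C(C)C)O[Si](C)(C)C(C)(C)C)c1OCc1ccccc1 | intermediate (not isolated)
27 | ring B phenol, 2-(ArC-methyl)-4-(ArA-methyl)-3,5-bis[(triisopropylsilyl)oxy]phenol | Oc1cc(O[Si](C(C)C)(C(C)C)C(C)C)c(Cc2c(OCc3ccccc3)c(C)c(OC)c(C(C)=O)c2OCc2ccccc2)c(O[Si](C(C)C)(C(C)C)C(C)C)c1Cc1c(OCc2ccccc2)c(C)c(OC)c(C(=O)C(C)C)c1OCc1ccccc1 | intermediate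
28 | (2R)-2-methylbutanoic acid | CC[C@@H](C)C(=O)O | starting material
29 | 2-(ArC-methyl)-4-(ArA-methyl)-3,5-bis[(triisopropylsilyl)oxy]phenyl (2R)-2-methylbutanoate | CC[C@@H](C)C(=O)Oc1cc(O[Si](C(C)C)(C(C)C)C(C)C)c(Cc2c(OCc3ccccc3)c(C)c(OC)c(C(C)=O)c2OCc2ccccc2)c(O[Si](C(C)C)(C(C)C)C(C)C)c1Cc1c(OCc2ccccc2)c(C)c(OC)c(C(=O)C(C)C)c1OCc1ccccc1 | intermediate
30 | 2-(HO-ArC-methyl)-4-(HO-ArA-methyl)-3,5-bis[(triisopropylsilyl)oxy]phenyl (2R)-2-methylbutanoate | CC[C@@H](C)C(=O)Oc1cc(O[Si](C(C)C)(C(C)C)C(C)C)c(Cc2c(O)c(C)c(OC)c(C(C)=O)c2O)c(O[Si](C(C)C)(C(C)C)C(C)C)c1Cc1c(O)c(C)c(OC)c(C(=O)C(C)C)c1O | intermediate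
31 | 3,5-dihydroxy-2-(HO-ArC-methyl)-4-(HO-ArA-methyl)phenyl (2R)-2-methylbutanoate | CC[C@@H](C)C(=O)Oc1cc(O)c(Cc2c(O)c(C)c(OC)c(C(C)=O)c2O)c(O)c1Cc1c(O)c(C)c(OC)c(C(=O)C(C)C)c1O | intermediate
32 | (2R)-1-{3-[(3-acetyl-2,6-dihydroxy-4-methoxy-5-methylphenyl)methyl]-5-{[2,6-dihydroxy-4-methoxy-3-methyl-5-(2-methylpropanoyl)phenyl]methyl}-2,4,6-trihydroxyphenyl}-2-methylbutan-1-one | CC[C@@H](C)C(=O)c1c(O)c(Cc2c(O)c(C)c(OC)c(C(C)=O)c2O)c(O)c(Cc2c(O)c(C)c(OC)c(C(=O)C(C)C)c2O)c1O | target

## Step count and least certain steps

Total: 22 steps. Longest linear sequence: 15 steps (steps 1–10, 18, 19–22).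

**Step 18 (key step).**
- What may go wrong: the 3-siloxy vinylketene may be diverted before it meets the alkyne, by dimerisation, by O-acylation of the phenolic product or by cycloaddition to a silyl enol ether. The bimolecular union of two bulky partners is slow, and the siloxyalkyne can rearrange to a silylketene if the temperature has to be raised much above 110 °C.
- Fallback: it sets out from 28, 9 and 20 and returns at 32. Acid 28 would be converted with oxalyl chloride (cat. DMF) into (2R)-2-methylbutanoyl chloride F1. F1 would acylate commercial phloroglucinol (AlCl3, CH2Cl2/PhNO2, 0 °C) to (2R)-2-methyl-1-(2,4,6-trihydroxyphenyl)butan-1-one F2. Friedel–Crafts benzylation of an excess of F2 with bromide 9 (Zn(OTf)2, CH2Cl2, −40 °C) would give the ring A-armed dimer F3. A second benzylation with bromide 20 at the one remaining ring carbon would give the tetra-O-benzyl trimer F4. Hydrogenolysis (H2, Pd/C) would give 32. The price is statistical control in the first benzylation.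

**Step 17 (the same applies to step 9).**
- What may go wrong: incomplete oxygen transfer to the acetylide, base-mediated propargyl-to-allenyl isomerisation through the doubly activated ArCH2 group, or loss of the enol ether to lithium alkoxide. An incomplete masking in step 16 would also leave a ketone that cannot survive this step.
- Fallback: it sets out from 20 and returns at 27. The oxygenation is moved to a simple substrate: ethynyloxy(triisopropyl)silane F5 would be prepared from lithium acetylide by the same peroxide oxygenation and O-silylation, lithiated and transmetalated with ZnCl2 to chloro{[(triisopropylsilyl)oxy]ethynyl}zinc F6, and coupled with bromide 20 under PdCl2(DPEphos) catalysis. This gives the unmasked ring C siloxyalkyne F7 with its ketone never exposed to a strong base. Heating F7 with 15 would give the phenol with only ring A masked, F8, which the acid stage of step 18 would convert into 27. This fallback depends on a reagent (F5, F6) that would first have to be established.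

**Step 22.**
- What may go wrong: erosion of the stereocentre by enolisation of the titanium-chelated ketone or through a ketene from the acylium ion, acid-induced opening and recombination of the diarylmethane bridges, and dealkylation of a methyl ether ortho to a ketone.
- Fallback: it sets out from 31 and returns at 32. A photo-Fries rearrangement (254–300 nm, degassed MeCN) would be used: homolysis of the ester O–C(=O) bond and in-cage recombination at C1, the only free ortho carbon, without acid or base. The ortho-hydroxyaryl ketones of the arms dissipate excitation by intramolecular proton transfer. No new compound is involved.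

**Step 15 (the same applies to step 7).**
- What may go wrong: benzylation at both ends of the ethynyl unit, reductive homocoupling of the very reactive benzylic bromide, and prototropic shift of the 3-arylpropyne to an allene.
- Fallback: it sets out from 18 and returns at 21. LiC≡CSiMe3 with CeCl3 (THF, −78 °C) would add to the aldehyde, which is far more electrophilic than the twisted isopropyl ketone, to give the racemic propargylic alcohol F9. Ionic deoxygenation (Et3SiH, CF3CO2H, CH2Cl2, −20 °C) would give the silyl alkyne F10, and K2CO3 in MeOH would give 21.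

## Further compounds

F1 | step 18 | (2R)-2-methylbutanoyl chloride | CC[C@@H](C)C(Cl)=O
F2 | step 18 | (2R)-2-methyl-1-(2,4,6-trihydroxyphenyl)butan-1-one | CC[C@@H](C)C(=O)c1c(O)cc(O)cc1O
F3 | step 18 | (2R)-1-[3-(ArA-methyl)-2,4,6-trihydroxyphenyl]-2-methylbutan-1-one | CC[C@@H](C)C(=O)c1c(O)cc(O)c(Cc2c(OCc3ccccc3)c(C)c(OC)c(C(C)=O)c2OCc2ccccc2)c1O
F4 | step 18 | (2R)-1-[3-(ArA-methyl)-5-(ArC-methyl)-2,4,6-trihydroxyphenyl]-2-methylbutan-1-one | CC[C@@H](C)C(=O)c1c(O)c(Cc2c(OCc3ccccc3)c(C)c(OC)c(C(C)=O)c2OCc2ccccc2)c(O)c(Cc2c(OCc3ccccc3)c(C)c(OC)c(C(=O)C(C)C)c2OCc2ccccc2)c1O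
F5 | step 17 | ethynyloxy(triisopropyl)silane | C#CO[Si](C(C)C)(C(C)C)C(C)C
F6 | step 17 | chloro{[(triisopropylsilyl)oxy]ethynyl}zinc | Cl[Zn]C#CO[Si](C(C)C)(C(C)C)C(C)C
F7 | step 17 | [3-(ArC)prop-1-yn-1-yl]oxy-triisopropylsilane | CC(C)[Si](C(C)C)(C(C)C)OC#CCc1c(OCc2ccccc2)c(C)c(OC)c(C(=O)C(C)C)c1OCc1ccccc1
F8 | step 17 | 2-(ArC-methyl)-4-(ArA*-methyl)-3,5-bis[(triisopropylsilyl)oxy]phenol | Oc1cc(O[Si](C(C)C)(C(C)C)C(C)C)c(Cc2c(OCc3ccccc3)c(C)c(OC)c(C(=C)O[Si](C)(C)C(C)(C)C)c2OCc2ccccc2)c(O[Si](C(C)C)(C(C)C)C(C)C)c1Cc1c(OCc2ccccc2)c(C)c(OC)c(C(=O)C(C)C)c1OCc1ccccc1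
F0 | step 22 | none | none
F9 | step 15 | 1-{2,4-bis(benzyloxy)-3-[1-hydroxy-3-(trimethylsilyl)prop-2-yn-1-yl]-6-methoxy-5-methylphenyl}-2-methylpropan-1-one (racemic) | CC(C)C(=O)c1c(OCc2ccccc2)c(C(O)C#C[Si](C)(C)C)c(OCc2ccccc2)c(C)c1OC
F10 | step 15 | 1-{2,4-bis(benzyloxy)-6-methoxy-5-methyl-3-[3-(trimethylsilyl)prop-2-yn-1-yl]phenyl}-2-methylpropan-1-one | CC(C)C(=O)c1c(OCc2ccccc2)c(CC#C[Si](C)(C)C)c(OCc2ccccc2)c(C)c1OC
A1 | alternative 1 | (R)-1-[2,4-bis(benzyloxy)-6-hydroxyphenyl]-2-methylbutan-1-one | CC[C@@H](C)C(=O)c1c(O)cc(OCc2ccccc2)cc1OCc1ccccc1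
A2 | alternative 2 | 1-(2,4-dihydroxy-6-methoxy-5-methylphenyl)ethanone | CC(=O)c1c(O)cc(O)c(C)c1OC
A3 | alternative 3 | (2R)-1-[3-(ArC-methyl)-2,4,6-trihydroxyphenyl]-2-methylbutan-1-one | CC[C@@H](C)C(=O)c1c(O)cc(O)c(Cc2c(OCc3ccccc3)c(C)c(OC)c(C(=O)C(C)C)c2OCc2ccccc2)c1O
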